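## Structural features

Sarmentosumin D is a (2S)-flavanone. Ring C is a chroman-4-one (O1, C2, C3, C4, C4a, C8a) fused to a fully substituted phloroglucinol ring A (oxygen at C5, C7 and C8a, carbon at C4a, C6 and C8), and C2 carries an unsubstituted phenyl ring B. C8 bears a chain of two 2-hydroxybenzyl units and C6 a chain of three. In every unit the CH2 group stands ortho to the hydroxyl of the outer ring and para to the hydroxyl of the inner ring, so the molecule holds five diarylmethane bridges and seven free phenols. C2 is the only stereocentre and has no stereogenic neighbour, but it is benzylic, bonded to O1 and β to the C4 ketone, so base opens ring C by retro-oxa-Michael reaction to an achiral 2'-hydroxychalcone and recloses it as the racemate. The other fragile points are the electron-rich diarylmethanes and ring A (transbenzylation in strong acid, oxidation), the C5 oxygen peri to the carbonyl (Lewis-acid dealkylation) and, under hydrogen, the C4 ketone and the benzylic C2–O1 bond. The real difficulty is regiochemical: C6 and C8 differ only in which flanking oxygen becomes O1, and the three-unit chain must sit between O5 and O7 and the two-unit chain between O7 and O1 without a separation of isomers. The key step exploits the fact that both chains end in the same 2-hydroxybenzyl group: its CH2-bearing ring carbon and the neighbouring OH-bearing carbon are C6 and C1 of a 6-arylidenecyclohex-2-enone, so both terminal rings can be attached as cyclohexenone rings and then aromatised.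

## Logic of the disconnections

27 is cut at its five O–CH2Ph bonds and leads back to 26. The five phenols of ring A and of the inner arm rings are masked through every polar step and freed in one neutral operation. The forward step must remove five benzyl groups without reducing the C4 ketone or cleaving the benzylic C2–O1 bond.

26 is cut at the two CH2–C(aryl) bonds that join each terminal phenol ring to its methylene group, giving 20 and two molecules of 23. The cut is placed there because both arms end identically and each terminal ring has the oxidation pattern of an isoaromatised arylidenecyclohexenone. Two aromatic rings and two bridges disappear at once and the arms shrink to aryl aldehydes. The forward step must take the two aldehydes and not the C4 ketone, react only at the α' carbon of 23, and stay non-basic so that C2 is kept.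

23 is cut at its O–Si bond and comes from 21 by kinetic deprotonation at C6; the cross-conjugated enolate must be trapped before it equilibrates.

20 is cut at C4–C4a and leads to 18. The only unsubstituted carbon of ring A lies ortho to the ether oxygen, so an intramolecular acylation can close ring C in one way only. The activation must be mild enough for the benzylic ether at C2, five benzyl ethers and two aldehydes.

18 is cut at the ester O–ethyl bond (17) and then at O1–C2, giving 15 and 16. The stereocentre comes from an enantiopure secondary alcohol by substitution with inversion, so the (R)-alcohol delivers (2S), and all of ring A is assembled beforehand on an achiral phenol. The demand is a clean SN2 reaction at a benzylic carbinol that can also eliminate to a cinnamate.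

15 is cut at its two C(aryl)–CHO bonds and leads to 13. The formyl groups are introduced by halogen–metal exchange and DMF before C2 exists. A carbonylation of a bis-bromide flavanone with amine base and heat would put the base-labile C2 at risk, and this order removes that risk without changing the precursor of the key step. The exchange must be run on a lithium phenoxide in the presence of five benzyl ethers.

13 is cut at the benzylic C–O bond of 12 and then at the bond between ring A and the carbinol carbon, giving 10 and 2. Phenol 10 has a mirror plane through C1 and C4, so its two free ring carbons, both ortho to the hydroxyl, are equivalent and mono-hydroxyalkylation can give one constitution only. The two-unit arm is thus placed next to the oxygen that becomes O1 by symmetry. The forward step must be a mono-addition.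

10 is cut at O–Si (9), at the two benzylic C–O bonds (8), at the aryl–carbinol bond of the second arm ring (6 and 2) and at the bond between ring A and the first carbinol carbon (4 and 2). The same aldehyde 2 is used three times: its formyl carbon is the electrophilic benzylic carbon and its bromide is first the latent nucleophile and then the latent formyl group. The lithiation of 4 must occur only between the two benzyloxy groups, para to the silyloxy group; the bulky, non-coordinating silyl ether is there to secure this.

4 is cut at O–Si and comes from 3; 2 is cut at O–benzyl and comes from 1.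

## Other disconnections considered

Alternative 1: The cut goes through ring A itself (C8a–C8, C6–C7 and C4a–C8a). In the forward direction the 3-ethoxycyclobutenone A1, carrying the complete three-unit arm at C2, is heated with the triisopropylsilyl ynol ether A2, carrying the complete two-unit arm. Four-electron ring opening to a vinylketene, [2+2] cycloaddition, a second four-electron opening and six-electron closure should give phenol A3 (Danheiser benzannulation).
- In favour: every substituent of ring A is placed by the connectivity of A1 and A2. The only free hydroxyl of A3 is the one that becomes O1 and C4a is its only unsubstituted carbon. The step is neutral and thermal.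
- Against: A1 and A2 each need an alkynyl ether built on a complete, benzyl-protected arm, so all five bridges and both terminal rings must exist before the annulation. The C5 oxygen emerges as an ethyl ether and needs a Lewis-acid dealkylation peri to the carbonyl. Ring C and C2 still have to be made afterwards.
- Comparison: on regiocontrol of ring A this alternative is the better one, because it depends neither on a directed lithiation nor on a symmetry argument. On C2 the two plans are equal, since both would use the same etherification and acylation. On step economy the chosen plan should be clearly shorter. Mechanistically the alternative replaces stepwise polar bond formation by a pericyclic cascade that is harder to troubleshoot at this size.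

Alternative 2: The cut is C2–C3. The diazo ketone A4 (O(C8a) as benzyl ether, the C5 oxygen as methyl ether, the other phenols as methoxymethyl ethers) is decomposed by a chiral dirhodium tetracarboxylate such as Rh2(PTTL)4 (the antipode that furnishes the (2S) product). The carbenoid carbon inserts into a benzylic C–H bond of the O-benzyl group and should give flavanone A5, with ring C closed and C2 set in one step.
- In favour: the stereocentre is created catalytically at the ring closure, with no stoichiometric chiral building block and no substitution at an elimination-prone carbinol.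
- Against: an acceptor-only carbenoid beside an ether oxygen can form an oxonium ylide and rearrange by [1,2]-shift to a 2-benzylbenzofuran-3-one. Six-membered closure by C–H insertion is less favoured than five-membered. The C5 methoxy group and the OCH2O groups offer further C–H bonds, and the electron-rich arenes invite aromatic cycloaddition. Enantiocontrol with acceptor-only diazo ketones is as a rule moderate. The C5 methyl ether needs a separate dealkylation, and A4 needs a hexasubstituted benzoic acid with complete arms.
- Comparison: in the way C2 is made the alternative is the better design in principle. On the regiochemical problem of ring A it is the equal of the chosen plan, since it solves none of it. In chemoselectivity and predictability it is weaker, because the chosen plan sets C2 by a stereospecific SN2 reaction. It is not shorter.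

Alternative 3: The cut is C4–C4a, made at the very end. The (S)-3-aryloxy-3-phenylpropanoic acid A6, already carrying both complete arms as benzyl ethers, is activated and acylates the only free carbon of ring A to give the hepta(benzyl) ether A7. Hydrogenolysis of seven benzyl ethers would finish the synthesis.
- In favour: the closure is regiospecific for lack of any other free position. C2 then meets only this cyclisation and the hydrogenolysis; no aldol or isoaromatisation is run on the flavanone.
- Against: both terminal rings must be attached as aryl units by extra diarylmethane-forming steps. The etherification with inversion is carried out on the largest phenol of the route. The regiochemical placing of the arms is not made easier.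
- Comparison: in the bond that closes ring C and in reaction type it is the equal of the chosen plan, which uses the same acylation in step 12. In the safety of C2 after its creation it is the better one. In step count the two plans should lie within one or two steps of each other. The chosen plan adds two rings and two bridges in one late operation from a C6 ketone, at the price that this operation is the least precedented of the route on a substrate of this complexity.

Key step: step 14

Remark on the chemistry: 3,5-bis(benzyloxy)phenol is taken as a commercial compound; because the C2–O1 bond is made with inversion, the hydroxy ester must be the (R)-enantiomer to give (2S).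

## Route

Step 1
Reactants: 1 5-bromosalicylaldehyde
Product: 2 2-(benzyloxy)-5-bromobenzaldehyde
Conditions: BnBr, K2CO3, DMF, rt
Reagents that add atoms: benzyl bromide, BrCc1ccccc1
Why: Williamson ether synthesis on the phenoxide of 1; the aldehyde and the aryl bromide are inert under these conditions.

Step 2
Reactants: 3 3,5-bis(benzyloxy)phenol
Product: 4 [3,5-bis(benzyloxy)phenoxy]tri(propan-2-yl)silane
Conditions: TIPSCl, imidazole, DMF, rt
Reagents that add atoms: chlorotri(propan-2-yl)silane, CC(C)[Si](Cl)(C(C)C)C(C)C
Why: Silylation of the only free phenol; the bulky triisopropylsilyl ether does not coordinate lithium, shields its two ortho positions and survives the later cold acid reduction.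

Step 3
Reactants: 4 [3,5-bis(benzyloxy)phenoxy]tri(propan-2-yl)silane; 2 2-(benzyloxy)-5-bromobenzaldehyde
Product: 6 [2,6-bis(benzyloxy)-4-(triisopropylsilyloxy)phenyl][2-(benzyloxy)-5-bromophenyl]methanol (racemic), via aryllithium 5 (not isolated)
Conditions: n-BuLi, TMEDA, THF, −20 → 0 °C; then 2, −78 → 0 °C; H2O
Reagents that add atoms: none
Why: Directed ortho-metalation: the C–H between the two benzyloxy groups is the most acidic and doubly coordinated, while the positions next to the silyloxy group are shielded. The aryllithium adds to the aldehyde of 2 faster than it exchanges with the electron-rich aryl bromide. This puts the first unit of the three-unit arm at the future C6.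

Step 4
Reactants: 6 [2,6-bis(benzyloxy)-4-(triisopropylsilyloxy)phenyl][2-(benzyloxy)-5-bromophenyl]methanol; 2 2-(benzyloxy)-5-bromobenzaldehyde
Product: 8 [2,6-bis(benzyloxy)-4-(triisopropylsilyloxy)phenyl]{2-(benzyloxy)-5-[(2-(benzyloxy)-5-bromophenyl)(hydroxy)methyl]phenyl}methanol (mixture of diastereomers), via dilithio intermediate 7 (not isolated)
Conditions: n-BuLi (2.1 equiv), THF, −78 °C; then 2, −78 → −20 °C; H2O
Reagents that add atoms: none
Why: The first equivalent of n-BuLi forms the alkoxide and the second effects bromine–lithium exchange para to the benzyloxy group. Addition of this aryllithium to a second molecule of 2 creates the second bridge carbon; the new aryl bromide enters only after the n-BuLi is consumed.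

Step 5
Reactants: 8 the diol from step 4
Product: 9 [3,5-bis(benzyloxy)-4-{2-(benzyloxy)-5-[2-(benzyloxy)-5-bromobenzyl]benzyl}phenoxy]tri(propan-2-yl)silane
Conditions: Et3SiH, TFA, CH2Cl2, −20 → 0 °C
Reagents that add atoms: none
Why: Ionic hydrogenation: both diaryl carbinols ionise to alkoxy-stabilised benzylic cations that are reduced by the silane, which also removes both transient stereocentres. Aryl bromide, benzyl ethers and the aryl silyl ether should tolerate cold TFA for a short time.

Step 6
Reactants: 9 the silyl ether from step 5
Product: 10 3,5-bis(benzyloxy)-4-{2-(benzyloxy)-5-[2-(benzyloxy)-5-bromobenzyl]benzyl}phenol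
Conditions: TBAF, THF, 0 °C; H2O
Reagents that add atoms: none
Why: Fluoride cleavage of the aryl silyl ether; it should give the mirror-symmetric phenol whose two free ring carbons are equivalent and both ortho to the hydroxyl.

Step 7
Reactants: 10 3,5-bis(benzyloxy)-4-{2-(benzyloxy)-5-[2-(benzyloxy)-5-bromobenzyl]benzyl}phenol; 2 2-(benzyloxy)-5-bromobenzaldehyde
Product: 12 3,5-bis(benzyloxy)-2-{[2-(benzyloxy)-5-bromophenyl](hydroxy)methyl}-4-{2-(benzyloxy)-5-[2-(benzyloxy)-5-bromobenzyl]benzyl}phenol (racemic), via bromomagnesium phenoxide 11 (not isolated)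
Conditions: EtMgBr (1.0 equiv), Et2O/toluene, 0 °C → rt; then 2 (1.0 equiv), toluene, rt; H2O
Reagents that add atoms: none
Why: ortho-Specific hydroxyalkylation of a bromomagnesium phenoxide with an aromatic aldehyde in a non-coordinating solvent: magnesium binds both oxygens and delivers the aldehyde to the ortho carbon through a six-membered transition state. Both ortho positions of 10 are equivalent and the para position is blocked, so only one constitution can form; the aryl bromides do not react with the Grignard base.

Step 8
Reactants: 12 the ortho-hydroxybenzhydrol from step 7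
Product: 13 3,5-bis(benzyloxy)-2-[2-(benzyloxy)-5-bromobenzyl]-4-{2-(benzyloxy)-5-[2-(benzyloxy)-5-bromobenzyl]benzyl}phenol
Conditions: Et3SiH (excess), TFA, CH2Cl2, −40 → 0 °C, dilute
Reagents that add atoms: none
Why: Ionic hydrogenation through the ortho-quinone methide or benzylic cation, which the trioxygenated ring stabilises strongly. Excess silane, low temperature and dilution should let hydride transfer outrun alkylation of the one free ring carbon.

Step 9
Reactants: 13 the bis-bromide phenol from step 8
Product: 15 3,5-bis(benzyloxy)-2-[2-(benzyloxy)-5-formylbenzyl]-4-{2-(benzyloxy)-5-[2-(benzyloxy)-5-formylbenzyl]benzyl}phenol, via trilithio intermediate 14 (not isolated)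
Conditions: t-BuLi (5.2 equiv), THF, −78 °C; then DMF, −78 → 0 °C; H2O
Reagents that add atoms: N,N-dimethylformamide, CN(C)C=O
Why: One equivalent deprotonates the phenol and two per bromide effect bromine–lithium exchange (the second destroys tert-butyl bromide); DMF then formylates both aryllithiums. The aldehydes are installed here so that no organometallic or basic carbonylation step is needed once C2 exists.

Step 10
Reactants: 15 the bis-aldehyde phenol from step 9; 16 ethyl (3R)-3-hydroxy-3-phenylpropanoate
Product: 17 ethyl (3S)-3-{3,5-bis(benzyloxy)-2-[2-(benzyloxy)-5-formylbenzyl]-4-{2-(benzyloxy)-5-[2-(benzyloxy)-5-formylbenzyl]benzyl}phenoxy}-3-phenylpropanoate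
Conditions: PPh3, DIAD, toluene, 0 °C → rt
Reagents that add atoms: none
Why: Mitsunobu etherification: the phenoxide displaces the oxyphosphonium group by SN2 with inversion, so the (R)-carbinol gives the (S)-ether and C2 is set here. The phenol has one unsubstituted ortho position and normal acidity; low temperature in toluene limits β-elimination to the cinnamate.

Step 11
Reactants: 17 the ether ester from step 10
Product: 18 (3S)-3-{3,5-bis(benzyloxy)-2-[2-(benzyloxy)-5-formylbenzyl]-4-{2-(benzyloxy)-5-[2-(benzyloxy)-5-formylbenzyl]benzyl}phenoxy}-3-phenylpropanoic acid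
Conditions: LiOH·H2O, THF/H2O, 0 °C → rt; then 1 M HCl
Reagents that add atoms: lithium hydroxide, [Li+].[OH-]
Why: Saponification: at low temperature hydroxide attacks the ester carbonyl faster than it removes the α-proton, so loss of the aryloxy group by elimination should stay minor. The aldehydes are not enolisable and the stereocentre is not involved.

Step 12
Reactants: 18 the acid from step 11
Product: 20 (2S)-5,7-bis(benzyloxy)-8-[2-(benzyloxy)-5-formylbenzyl]-6-{2-(benzyloxy)-5-[2-(benzyloxy)-5-formylbenzyl]benzyl}-2-phenyl-2,3-dihydro-4H-chromen-4-one, via mixed trifluoroacetic anhydride 19 (not isolated)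
Conditions: TFAA (1.5 equiv), CH2Cl2, 0 °C → rt
Reagents that add atoms: none
Why: Intramolecular Friedel–Crafts acylation: the mixed anhydride acylates the only unsubstituted carbon of the trioxygenated ring, which lies ortho to the ether oxygen, through a six-membered transition state. The ring is activated enough that no Lewis acid is needed, which protects the benzylic ether at C2 and the benzyl ethers. The formyl-bearing rings are deactivated and do not compete.

Step 13
Reactants: 21 cyclohex-2-en-1-one
Product: 23 2-(trimethylsilyloxy)cyclohexa-1,3-diene, via lithium dienolate 22 (not isolated)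
Conditions: LiN(iPr)2, THF, −78 °C; then TMSCl, −78 °C → rt; distillation
Reagents that add atoms: chlorotrimethylsilane, C[Si](C)(C)Cl
Why: Kinetic deprotonation of the enone at C6 (α') gives the cross-conjugated dienolate, which is silylated on oxygen before it can equilibrate to the extended dienolate.

Step 14
Reactants: 20 the (2S)-flavanone bis-aldehyde from step 12; 23 2-(trimethylsilyloxy)cyclohexa-1,3-diene
Product: 26 (2S)-5,7-bis(benzyloxy)-8-[2-(benzyloxy)-5-(2-hydroxybenzyl)benzyl]-6-{2-(benzyloxy)-5-[2-(benzyloxy)-5-(2-hydroxybenzyl)benzyl]benzyl}-2-phenyl-2,3-dihydro-4H-chromen-4-one, via bis-aldol 24 (not isolated), via bis(arylidene) dienone 25 (not isolated)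
Conditions: 23 (4 equiv), BF3·OEt2 (3 equiv), CH2Cl2, −78 °C; aq. NaHCO3; then TsOH·H2O (cat.), toluene, 70 °C, dilute
Reagents that add atoms: none
Why: BF3·OEt2 coordinates each formyl oxygen and the silyl dienol ether attacks through its terminal enol carbon (the α' carbon of the enone), a Mukaiyama aldol addition that should give the bis(β-hydroxy enone) 24 as a mixture of diastereomers. In the acid stage each aldol, being benzylic and para to a benzyloxy group, ionises and loses a proton to give the (E)-6-arylidenecyclohex-2-enone 25; protonation of the dienone and proton shifts through a dienol and an arenium ion then move the exocyclic double bond into the ring, driven by aromatisation to the 2-benzylphenol. The closest known reaction types are the Lewis-acid Mukaiyama aldol of 2-silyloxy-1,3-dienes with aromatic aldehydes and the acid-promoted isoaromatisation of arylidenecyclohexenones to 2-benzylphenols. No ring is closed: both six-membered carbocycles arrive intact from cyclohexenone and are only aromatised, and the two new bonds are the CH2–C(aryl) bonds to the terminal rings. No stereocentre is created that survives, since the carbinol and ring centres of 24 are destroyed on dehydration and C2 is not touched. Selectivity for the two aldehydes over the C4 ketone rests on the ketone being a hindered, doubly ortho-substituted vinylogous ester; selectivity for the α' carbon is built into the cross-conjugated dienol ether and places each new OH ortho to its CH2. Both stages are acidic, so the base-triggered retro-oxa-Michael opening of ring C cannot occur, and ring A has no free carbon that the benzylic cations could attack.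

Step 15
Reactants: 26 the penta(benzyl) ether from step 14
Product: 27 sarmentosumin D
Conditions: H2 (1 atm), Pd/C, EtOAc/MeOH, rt, stopped after uptake of five equivalents
Reagents that add atoms: none
Why: Hydrogenolysis of five aryl benzyl ethers over palladium on carbon under neutral conditions. The C4 ketone and the benzylic C2–O1 bond of a flavanone are reduced much more slowly than aryl benzyl ethers, and the diarylmethane bridges are inert, so C2 should stay (S).

## Compound list

1 | 5-bromosalicylaldehyde | O=Cc1cc(Br)ccc1O | starting material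
2 | 2-(benzyloxy)-5-bromobenzaldehyde | O=Cc1cc(Br)ccc1OCc1ccccc1 | intermediate
3 | 3,5-bis(benzyloxy)phenol | Oc1cc(OCc2ccccc2)cc(OCc2ccccc2)c1 | starting material
4 | [3,5-bis(benzyloxy)phenoxy]tri(propan-2-yl)silane | CC(C)[Si](Oc1cc(OCc2ccccc2)cc(OCc2ccccc2)c1)(C(C)C)C(C)C | intermediate
5 | [2,6-bis(benzyloxy)-4-(triisopropylsilyloxy)phenyl]lithium | [Li]c1c(OCc2ccccc2)cc(O[Si](C(C)C)(C(C)C)C(C)C)cc1OCc1ccccc1 | intermediate
6 | [2,6-bis(benzyloxy)-4-(triisopropylsilyloxy)phenyl][2-(benzyloxy)-5-bromophenyl]methanol (racemic) | OC(c1cc(Br)ccc1OCc1ccccc1)c1c(OCc2ccccc2)cc(O[Si](C(C)C)(C(C)C)C(C)C)cc1OCc1ccccc1 | intermediate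
7 | lithium alkoxide of 6 carrying lithium in place of bromine | [Li]OC(c1cc([Li])ccc1OCc1ccccc1)c1c(OCc2ccccc2)cc(O[Si](C(C)C)(C(C)C)C(C)C)cc1OCc1ccccc1 | intermediate
8 | [2,6-bis(benzyloxy)-4-(triisopropylsilyloxy)phenyl]{2-(benzyloxy)-5-[(2-(benzyloxy)-5-bromophenyl)(hydroxy)methyl]phenyl}methanol (mixture of diastereomers) | OC(c1cc(C(O)c2cc(Br)ccc2OCc2ccccc2)ccc1OCc1ccccc1)c1c(OCc2ccccc2)cc(O[Si](C(C)C)(C(C)C)C(C)C)cc1OCc1ccccc1 | intermediate
9 | [3,5-bis(benzyloxy)-4-{2-(benzyloxy)-5-[2-(benzyloxy)-5-bromobenzyl]benzyl}phenoxy]tri(propan-2-yl)silane | CC(C)[Si](Oc1cc(OCc2ccccc2)c(Cc2cc(Cc3cc(Br)ccc3OCc3ccccc3)ccc2OCc2ccccc2)c(OCc2ccccc2)c1)(C(C)C)C(C)C | intermediate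
10 | 3,5-bis(benzyloxy)-4-{2-(benzyloxy)-5-[2-(benzyloxy)-5-bromobenzyl]benzyl}phenol | Oc1cc(OCc2ccccc2)c(Cc2cc(Cc3cc(Br)ccc3OCc3ccccc3)ccc2OCc2ccccc2)c(OCc2ccccc2)c1 | intermediate
11 | bromomagnesium phenoxide of 10 | Br[Mg]Oc1cc(OCc2ccccc2)c(Cc2cc(Cc3cc(Br)ccc3OCc3ccccc3)ccc2OCc2ccccc2)c(OCc2ccccc2)c1 | intermediate
12 | 3,5-bis(benzyloxy)-2-{[2-(benzyloxy)-5-bromophenyl](hydroxy)methyl}-4-{2-(benzyloxy)-5-[2-(benzyloxy)-5-bromobenzyl]benzyl}phenol (racemic) | Oc1cc(OCc2ccccc2)c(Cc2cc(Cc3cc(Br)ccc3OCc3ccccc3)ccc2OCc2ccccc2)c(OCc2ccccc2)c1C(O)c1cc(Br)ccc1OCc1ccccc1 | intermediate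
13 | 3,5-bis(benzyloxy)-2-[2-(benzyloxy)-5-bromobenzyl]-4-{2-(benzyloxy)-5-[2-(benzyloxy)-5-bromobenzyl]benzyl}phenol | Oc1cc(OCc2ccccc2)c(Cc2cc(Cc3cc(Br)ccc3OCc3ccccc3)ccc2OCc2ccccc2)c(OCc2ccccc2)c1Cc1cc(Br)ccc1OCc1ccccc1 | intermediate
14 | lithium phenoxide of 13 carrying lithium in place of both bromines | [Li]Oc1cc(OCc2ccccc2)c(Cc2cc(Cc3cc([Li])ccc3OCc3ccccc3)ccc2OCc2ccccc2)c(OCc2ccccc2)c1Cc1cc([Li])ccc1OCc1ccccc1 | intermediate
15 | 3,5-bis(benzyloxy)-2-[2-(benzyloxy)-5-formylbenzyl]-4-{2-(benzyloxy)-5-[2-(benzyloxy)-5-formylbenzyl]benzyl}phenol | Oc1cc(OCc2ccccc2)c(Cc2cc(Cc3cc(C=O)ccc3OCc3ccccc3)ccc2OCc2ccccc2)c(OCc2ccccc2)c1Cc1cc(C=O)ccc1OCc1ccccc1 | intermediate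
16 | ethyl (3R)-3-hydroxy-3-phenylpropanoate | CCOC(=O)C[C@H](c1ccccc1)O | starting material
17 | ethyl (3S)-3-{3,5-bis(benzyloxy)-2-[2-(benzyloxy)-5-formylbenzyl]-4-{2-(benzyloxy)-5-[2-(benzyloxy)-5-formylbenzyl]benzyl}phenoxy}-3-phenylpropanoate | CCOC(=O)C[C@@H](c1ccccc1)Oc1cc(OCc2ccccc2)c(Cc2cc(Cc3cc(C=O)ccc3OCc3ccccc3)ccc2OCc2ccccc2)c(OCc2ccccc2)c1Cc1cc(C=O)ccc1OCc1ccccc1 | intermediate
18 | (3S)-3-{3,5-bis(benzyloxy)-2-[2-(benzyloxy)-5-formylbenzyl]-4-{2-(benzyloxy)-5-[2-(benzyloxy)-5-formylbenzyl]benzyl}phenoxy}-3-phenylpropanoic acid | OC(=O)C[C@@H](c1ccccc1)Oc1cc(OCc2ccccc2)c(Cc2cc(Cc3cc(C=O)ccc3OCc3ccccc3)ccc2OCc2ccccc2)c(OCc2ccccc2)c1Cc1cc(C=O)ccc1OCc1ccccc1 | intermediate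
19 | mixed anhydride of 18 with trifluoroacetic acid | O=C(OC(=O)C(F)(F)F)C[C@@H](c1ccccc1)Oc1cc(OCc2ccccc2)c(Cc2cc(Cc3cc(C=O)ccc3OCc3ccccc3)ccc2OCc2ccccc2)c(OCc2ccccc2)c1Cc1cc(C=O)ccc1OCc1ccccc1 | intermediate
20 | (2S)-5,7-bis(benzyloxy)-8-[2-(benzyloxy)-5-formylbenzyl]-6-{2-(benzyloxy)-5-[2-(benzyloxy)-5-formylbenzyl]benzyl}-2-phenyl-2,3-dihydro-4H-chromen-4-one | O=C1C[C@@H](c2ccccc2)Oc2c(Cc3cc(C=O)ccc3OCc3ccccc3)c(OCc3ccccc3)c(Cc3cc(Cc4cc(C=O)ccc4OCc4ccccc4)ccc3OCc3ccccc3)c(OCc3ccccc3)c21 | intermediate
21 | cyclohex-2-en-1-one | O=C1C=CCCC1 | starting material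
22 | lithium cyclohexa-1,5-dien-1-olate | [Li]OC1=CCCC=C1 | intermediate
23 | 2-(trimethylsilyloxy)cyclohexa-1,3-diene | C[Si](C)(C)OC1=CCCC=C1 | intermediate
24 | bis-aldol: 20 with each CHO replaced by CH(OH)(2-oxocyclohex-3-en-1-yl), (2S), mixture of diastereomers at the new centres | O=C1C[C@@H](c2ccccc2)Oc2c(Cc3cc(C(O)C4CCC=CC4=O)ccc3OCc3ccccc3)c(OCc3ccccc3)c(Cc3cc(Cc4cc(C(O)C5CCC=CC5=O)ccc4OCc4ccccc4)ccc3OCc3ccccc3)c(OCc3ccccc3)c21 | intermediate
25 | bis(arylidene) dienone: 20 with each CHO replaced by (E)-CH=(2-oxocyclohex-3-en-1-ylidene), (2S) | O=C1C[C@@H](c2ccccc2)Oc2c(Cc3cc(/C=C4\CCC=CC4=O)ccc3OCc3ccccc3)c(OCc3ccccc3)c(Cc3cc(Cc4cc(/C=C5\CCC=CC5=O)ccc4OCc4ccccc4)ccc3OCc3ccccc3)c(OCc3ccccc3)c21 | intermediate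
26 | (2S)-5,7-bis(benzyloxy)-8-[2-(benzyloxy)-5-(2-hydroxybenzyl)benzyl]-6-{2-(benzyloxy)-5-[2-(benzyloxy)-5-(2-hydroxybenzyl)benzyl]benzyl}-2-phenyl-2,3-dihydro-4H-chromen-4-one | O=C1C[C@@H](c2ccccc2)Oc2c(Cc3cc(Cc4ccccc4O)ccc3OCc3ccccc3)c(OCc3ccccc3)c(Cc3cc(Cc4cc(Cc5ccccc5O)ccc4OCc4ccccc4)ccc3OCc3ccccc3)c(OCc3ccccc3)c21 | intermediate
27 | sarmentosumin D, (2S)-5,7-dihydroxy-8-[2-hydroxy-5-(2-hydroxybenzyl)benzyl]-6-{2-hydroxy-5-[2-hydroxy-5-(2-hydroxybenzyl)benzyl]benzyl}-2-phenyl-2,3-dihydro-4H-chromen-4-one | O=C1C[C@@H](c2ccccc2)Oc2c(Cc3cc(Cc4ccccc4O)ccc3O)c(O)c(Cc3cc(Cc4cc(Cc5ccccc5O)ccc4O)ccc3O)c(O)c21 | target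

## Step count and least certain steps

Total: 15 steps. Longest linear sequence: 13 steps (3 → 27 through steps 2 to 12, 14 and 15); steps 1 and 13 are side branches.

Step 14 (key step). The most likely failure is cationic cross-linking: each aldol ionises to a para-alkoxybenzylic cation in the acid stage, and this cation may alkylate the newly formed phenol rings or the other arm faster than it loses a proton. Stalling at the cross-conjugated dienone and Lewis-acid-assisted loss of the C5 benzyl group are the secondary concerns. Fallback: the terminal rings are brought in already aromatic. 2-Iodophenol is protected (MOMCl, iPr2NEt) as 1-iodo-2-(methoxymethoxy)benzene F1. Nozaki–Hiyama–Kishi coupling of F1 with 20 (CrCl2, catalytic NiCl2, DMF, rt; the organochromium reagent made from divalent chromium adds to aldehydes and not to ketones, and the medium is not basic) should give the bis(diarylmethanol) F2. Et3SiH and TFA in CH2Cl2 then reduce both carbinols and remove both methoxymethyl groups. The fallback sets out from 20 and returns at 26.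

Step 3. The most likely failure is deprotonation at a benzylic OCH2Ph position followed by [1,2]-Wittig rearrangement, or lithiation next to the silyl ether with migration of silicon to carbon. Fallback: the polarity of the first bridge is reversed so that a formyl group marks the ring A carbon. Commercial 2,4,6-trihydroxybenzaldehyde is silylated at its non-chelated 4-hydroxyl (TIPSCl, imidazole) to 2,6-dihydroxy-4-(triisopropylsilyloxy)benzaldehyde F3. Both chelated hydroxyls are benzylated under neutral Mitsunobu conditions (BnOH, PPh3, DIAD) to 2,6-bis(benzyloxy)-4-(triisopropylsilyloxy)benzaldehyde F4. Commercial 2,4-dibromophenol is benzylated (BnBr, K2CO3) to 1-(benzyloxy)-2,4-dibromobenzene F5, whose bromine ortho to oxygen is exchanged selectively (iPrMgCl·LiCl, THF, −15 °C) to [2-(benzyloxy)-5-bromophenyl]magnesium chloride F6. Addition of F6 to F4 should give 6. The fallback sets out from the two commercial phenols and returns at 6.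

Step 7. The most likely failure is over-reaction: the magnesium alkoxide of the first adduct may ionise to an ortho-quinone methide that is trapped by a second phenoxide, or a second aldehyde may add at the other ortho position. Fallback: cationic benzylation in place of chelate-directed carbonyl addition. 2 is reduced (NaBH4, MeOH) to [2-(benzyloxy)-5-bromophenyl]methanol F7. Friedel–Crafts benzylation of 10 with F7 (catalytic Sc(OTf)3, CH2Cl2, rt, 10 in excess and recovered) should give 13 directly, since only the two equivalent ortho carbons of ring A are strongly activated. The fallback sets out from 10 and returns at 13.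

Step 9. The most likely failure is incomplete double exchange, or protonation of one aryllithium by the diarylmethane CH2 groups before DMF is added, giving mono-formylated or debrominated material. Fallback: the bromides are carried through ring C and formylated by carbonylation. Mitsunobu reaction of 13 with 16 (PPh3, DIAD) should give the bis-bromide ether ester F8, LiOH the acid F9 and TFAA the bis-bromide flavanone F10. Formylation of both bromides (Pd(OAc)2, di(1-adamantyl)-n-butylphosphine, CO/H2, TMEDA, toluene, 100 °C) then gives 20. The fallback sets out from 13 and returns at 20. Its weakness is amine base and heat on the flavanone, which is why it is not the first choice.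

Step 10. The most likely failure is β-elimination of the activated benzylic alcohol to ethyl cinnamate, and partial ionisation at the benzylic carbon, which would erode the inversion. Fallback: the same C–O bond is made by opening a β-lactone. 16 is hydrolysed (LiOH) to (R)-3-hydroxy-3-phenylpropanoic acid F11, which is cyclised with retention by carboxyl activation (PhSO2Cl, pyridine, 0 °C) to (R)-4-phenyloxetan-2-one F12. The sodium phenoxide of 15 (NaH, DMF, 0 °C → rt) should open F12 at the benzylic carbon by alkyl–oxygen cleavage with inversion and give the acid 18 directly. The fallback sets out from 15 and 16 and returns at 18.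

## Further compounds

F1 | step 14 | 1-iodo-2-(methoxymethoxy)benzene | COCOc1ccccc1I
F2 | step 14 | (2S)-flavanone 20 with each CHO replaced by CH(OH)[2-(methoxymethoxy)phenyl] (mixture of diastereomers) | O=C1C[C@@H](c2ccccc2)Oc2c(Cc3cc(C(O)c4ccccc4OCOC)ccc3OCc3ccccc3)c(OCc3ccccc3)c(Cc3cc(Cc4cc(C(O)c5ccccc5OCOC)ccc4OCc4ccccc4)ccc3OCc3ccccc3)c(OCc3ccccc3)c21
F3 | step 3 | 2,6-dihydroxy-4-(triisopropylsilyloxy)benzaldehyde | O=Cc1c(O)cc(O[Si](C(C)C)(C(C)C)C(C)C)cc1O
F4 | step 3 | 2,6-bis(benzyloxy)-4-(triisopropylsilyloxy)benzaldehyde | O=Cc1c(OCc2ccccc2)cc(O[Si](C(C)C)(C(C)C)C(C)C)cc1OCc1ccccc1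
F5 | step 3 | 1-(benzyloxy)-2,4-dibromobenzene | Brc1ccc(OCc2ccccc2)c(Br)c1
F6 | step 3 | [2-(benzyloxy)-5-bromophenyl]magnesium chloride | Cl[Mg]c1cc(Br)ccc1OCc1ccccc1
F7 | step 7 | [2-(benzyloxy)-5-bromophenyl]methanol | OCc1cc(Br)ccc1OCc1ccccc1
F8 | step 9 | ethyl (3S)-3-{3,5-bis(benzyloxy)-2-[2-(benzyloxy)-5-bromobenzyl]-4-{2-(benzyloxy)-5-[2-(benzyloxy)-5-bromobenzyl]benzyl}phenoxy}-3-phenylpropanoate | CCOC(=O)C[C@@H](c1ccccc1)Oc1cc(OCc2ccccc2)c(Cc2cc(Cc3cc(Br)ccc3OCc3ccccc3)ccc2OCc2ccccc2)c(OCc2ccccc2)c1Cc1cc(Br)ccc1OCc1ccccc1
F9 | step 9 | (3S)-3-{3,5-bis(benzyloxy)-2-[2-(benzyloxy)-5-bromobenzyl]-4-{2-(benzyloxy)-5-[2-(benzyloxy)-5-bromobenzyl]benzyl}phenoxy}-3-phenylpropanoic acid | OC(=O)C[C@@H](c1ccccc1)Oc1cc(OCc2ccccc2)c(Cc2cc(Cc3cc(Br)ccc3OCc3ccccc3)ccc2OCc2ccccc2)c(OCc2ccccc2)c1Cc1cc(Br)ccc1OCc1ccccc1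
F10 | step 9 | (2S)-5,7-bis(benzyloxy)-8-[2-(benzyloxy)-5-bromobenzyl]-6-{2-(benzyloxy)-5-[2-(benzyloxy)-5-bromobenzyl]benzyl}-2-phenyl-2,3-dihydro-4H-chromen-4-one | O=C1C[C@@H](c2ccccc2)Oc2c(Cc3cc(Br)ccc3OCc3ccccc3)c(OCc3ccccc3)c(Cc3cc(Cc4cc(Br)ccc4OCc4ccccc4)ccc3OCc3ccccc3)c(OCc3ccccc3)c21
F11 | step 10 | (3R)-3-hydroxy-3-phenylpropanoic acid | OC(=O)C[C@H](c1ccccc1)O
F12 | step 10 | (4R)-4-phenyloxetan-2-one | O=C1C[C@H](c2ccccc2)O1
A1 | alternative 1 | 3-ethoxy-2-{2-(benzyloxy)-5-[2-(benzyloxy)-5-(2-(benzyloxy)benzyl)benzyl]benzyl}cyclobut-2-en-1-one | CCOC1=C(Cc2cc(Cc3cc(Cc4ccccc4OCc4ccccc4)ccc3OCc3ccccc3)ccc2OCc2ccccc2)C(=O)C1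
A2 | alternative 1 | ({3-[2-(benzyloxy)-5-(2-(benzyloxy)benzyl)phenyl]prop-1-yn-1-yl}oxy)tri(propan-2-yl)silane | CC(C)[Si](OC#CCc1cc(Cc2ccccc2OCc2ccccc2)ccc1OCc1ccccc1)(C(C)C)C(C)C
A3 | alternative 1 | pentasubstituted ring A phenol (free OH at C8a, OEt at C5, triisopropylsilyl ether at C7, both arms as benzyl ethers) | Oc1cc(OCC)c(Cc2cc(Cc3cc(Cc4ccccc4OCc4ccccc4)ccc3OCc3ccccc3)ccc2OCc2ccccc2)c(O[Si](C(C)C)(C(C)C)C(C)C)c1Cc1cc(Cc2ccccc2OCc2ccccc2)ccc1OCc1ccccc1
A4 | alternative 2 | diazomethyl aryl ketone of ring A (benzyl ether on the oxygen of C8a, OMe at C5, other phenols as methoxymethyl ethers) | [N-]=[N+]=CC(=O)c1c(OC)c(Cc2cc(Cc3cc(Cc4ccccc4OCOC)ccc3OCOC)ccc2OCOC)c(OCOC)c(Cc2cc(Cc3ccccc3OCOC)ccc2OCOC)c1OCc1ccccc1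
A5 | alternative 2 | (2S)-flavanone, 5-methyl ether, other phenols as methoxymethyl ethers | O=C1C[C@@H](c2ccccc2)Oc2c(Cc3cc(Cc4ccccc4OCOC)ccc3OCOC)c(OCOC)c(Cc3cc(Cc4cc(Cc5ccccc5OCOC)ccc4OCOC)ccc3OCOC)c(OC)c21
A6 | alternative 3 | (3S)-3-aryloxy-3-phenylpropanoic acid carrying both complete arms as benzyl ethers | OC(=O)C[C@@H](c1ccccc1)Oc1cc(OCc2ccccc2)c(Cc2cc(Cc3cc(Cc4ccccc4OCc4ccccc4)ccc3OCc3ccccc3)ccc2OCc2ccccc2)c(OCc2ccccc2)c1Cc1cc(Cc2ccccc2OCc2ccccc2)ccc1OCc1ccccc1
A7 | alternative 3 | hepta(benzyl) ether of sarmentosumin D | O=C1C[C@@H](c2ccccc2)Oc2c(Cc3cc(Cc4ccccc4OCc4ccccc4)ccc3OCc3ccccc3)c(OCc3ccccc3)c(Cc3cc(Cc4cc(Cc5ccccc5OCc5ccccc5)ccc4OCc4ccccc4)ccc3OCc3ccccc3)c(OCc3ccccc3)c21
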